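Ring A (C1 butyryl, C2 OH, C3 bridge, C4 OH, C5 methyl, C6 OMe) is cut at C2–C3. The feature exploited is that C2–C1–C6–C5–C4, with OMe ortho to the butyryl group, is the C2–C6 backbone of a 3-butyryl-4-methoxy-5-methyl-2-pyrone. The precursor is that pyrone, an isomer of the target, carrying finished ring B at the end of a CH2CH2 chain on pyrone C6. Magnesium methoxide opens the lactone, and the α-CH2 of the freed ketone then attacks the new ester (Claisen). One operation closes ring A, places all six substituents, and turns the inner CH2 into arene C3, leaving the outer CH2 as the bridge.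

Key step: step 8

Remark on the chemistry: the target has no stereocentre and no stereogenic double bond, so it is achiral and no enantiomer has to be selected; ring B is written in the enol tautomer of the given SMILES; 1-(2,4,6-trihydroxyphenyl)propan-1-one (flopropione) is taken as a purchasable compound.

Step 1
Reactants: 1 3-methylpentane-2,4-dione
Product: 2 4-methyl-3,5-dioxohexanoic acid
Conditions: LDA (2.2 equiv), THF, −78 → 0 °C; CO2 (g), −78 °C → rt; cold 2 M HCl
Reagents that add atoms: carbon dioxide, O=C=O
Why: The 1,3-dianion of a β-diketone reacts at its more basic terminal carbanion (Hauser–Harris dianion carboxylation), and because the diketone is symmetrical only one keto acid can form.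

Step 2
Reactants: 2 4-methyl-3,5-dioxohexanoic acid
Product: 3 4-hydroxy-5,6-dimethyl-2H-pyran-2-one
Conditions: Ac2O, rt
Reagents that add atoms: none
Why: Acetic anhydride activates the acid as a mixed anhydride that the enol oxygen of the δ-carbonyl captures, which is the known cyclodehydration of 3,5-dioxo acids to 4-hydroxy-2-pyrones.

Step 3
Reactants: 3 4-hydroxy-5,6-dimethyl-2H-pyran-2-one; 4 butanoic acid
Product: 6 3-butanoyl-4-hydroxy-5,6-dimethyl-2H-pyran-2-one, via pyranyl butanoate 5 (not isolated)
Conditions: DCC (1.1 equiv), DMAP (0.3 equiv), toluene, rt, then 90 °C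
Reagents that add atoms: none
Why: Steglich O-acylation is followed by the DMAP-mediated O-to-C acyl shift (Fries-type rearrangement of the enol ester) to C3, the only free nucleophilic carbon, and this is the standard entry to 3-acyl-4-hydroxy-2-pyrones.

Step 4
Reactants: 6 3-butanoyl-4-hydroxy-5,6-dimethyl-2H-pyran-2-one
Product: 7 3-butanoyl-4-methoxy-5,6-dimethyl-2H-pyran-2-one
Conditions: Me2SO4 (1.2 equiv), K2CO3 (1.5 equiv), acetone, reflux
Reagents that add atoms: dimethyl sulfate, COS(=O)(=O)OC
Why: In this Williamson-type O-alkylation the hard sulfate electrophile should methylate the acidic enolate on oxygen, and carbonate/sulfate conditions favour the 4-methoxy-2-pyrone over the 2-methoxy-4-pyrone isomer and over C3-methylation.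

Step 5
Reactants: 7 3-butanoyl-4-methoxy-5,6-dimethyl-2H-pyran-2-one
Product: 8 3-butanoyl-6-[(E)-2-(dimethylamino)ethenyl]-4-methoxy-5-methyl-2H-pyran-2-one
Conditions: DMF-DMA (1.5 equiv), toluene, 90 °C
Reagents that add atoms: N,N-dimethylformamide dimethyl acetal, COC(OC)N(C)C
Why: The 6-CH3 is the vinylogous α-position of both the lactone and the butyryl carbonyl and so holds the most acidic C–H, so the amide-acetal condensation (Leimgruber–Batcho-type enamination, known for activated methylpyrones) should occur there rather than at the unconjugated 5-CH3 or the less acidic, more hindered butyryl α-CH2, giving the thermodynamic E enamine.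

Step 6
Reactants: 9 1-(2,4,6-trihydroxyphenyl)propan-1-one (flopropione)
Product: 10 3,5-dihydroxy-6,6-dimethyl-2-propanoylcyclohexa-2,4-dien-1-one (propionylfilicinic acid)
Conditions: NaOMe (3 equiv), MeI (2.2 equiv), MeOH, 0 °C → rt; 1 M HCl
Reagents that add atoms: iodomethane, CI
Why: Dearomative geminal C-methylation of an acylphloroglucinol polyanion is the known route to acylfilicinic acids, since the first methyl makes its carbon the most nucleophilic site and limiting MeI holds back further methylation.

Step 7
Reactants: 8 3-butanoyl-6-[(E)-2-(dimethylamino)ethenyl]-4-methoxy-5-methyl-2H-pyran-2-one; 10 propionylfilicinic acid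
Product: 12 3-butanoyl-6-[2-(2,6-dihydroxy-3,3-dimethyl-4-oxo-5-propanoylcyclohexa-1,5-dien-1-yl)ethyl]-4-methoxy-5-methyl-2H-pyran-2-one, via alkylidene triketone 11 (not isolated)
Conditions: Hantzsch ester (diethyl 2,6-dimethyl-1,4-dihydropyridine-3,5-dicarboxylate, 1.2 equiv), AcOH–CH2Cl2 1:4, 35 °C
Reagents that add atoms: none
Why: Acid protonates the push–pull enamine at the carbon next to the pyrone, the only free ring CH of 10 adds to the iminium carbon and dimethylamine is lost (the Mannich/Knoevenagel addition–elimination known for enaminones with cyclic 1,3-dicarbonyls), and Hantzsch ester reduces alkylidene 11 at once as in three-component reductive alkylation, which forestalls 2:1 adducts while the amine stays protonated and away from C4–OMe.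

Step 8
Reactants: 12 3-butanoyl-6-[2-(2,6-dihydroxy-3,3-dimethyl-4-oxo-5-propanoylcyclohexa-1,5-dien-1-yl)ethyl]-4-methoxy-5-methyl-2H-pyran-2-one
Product: 14 aspidin PB, via ring-opened keto ester 13 (not isolated)
Conditions: Mg(OMe)2 (8 equiv), MeOH, Ar, 65 °C (sealed vessel, up to 100 °C, only if 13 persists); then cold 1 M HCl
Reagents that add atoms: none
Why: Methoxide adds to the lactone carbonyl (pyrone C2) of 12, whose ring B is parked as an inert magnesium dienolate, and opens the ring to keto ester 13; the enolate of the freed ketone on its chain-CH2 side attacks the ester carbonyl, methoxide leaves and enolisation gives the arene, so the net change is an isomerisation that forms the ring A bond C2–C3. The closest known reaction type is the alkoxide- or magnesium alkoxide-induced isomerisation of 6-alkyl-4-methoxy-2-pyrones and of polyketo esters to phloroglucinols by intramolecular Claisen condensation, applied here to a 3-acyl member of that class. Ring A closes in the 6-(enolendo)-exo-trig mode, because both enolate carbons become ring atoms, and this mode is favoured for six-membered rings. No stereocentre is created, and the labile methyl-bearing sp3 carbon of 13 disappears on aromatisation. The step needs attack on the ester to outrun the two aldol-type closures through the butyryl group (butyryl α-CH2 on the freed ketone, chain CH2 on the butyryl carbonyl), retro-Claisen loss of butyryl, and base-induced redistribution of the new methylene bridge. It is secured by the E alkene inherited from the pyrone, which holds ester and ketone chain cis, by Mg2+ chelation of the ester/butyryl pair, which activates the ester and ties up the butyryl group, by the degenerate MeO-for-MeO exchange at the vinylogous ester carbon, and by irreversible deprotonation of the acidic acylphloroglucinol at the lowest temperature that gives conversion.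

Compound list
1 | 3-methylpentane-2,4-dione | CC(=O)C(C)C(C)=O | starting material
2 | 4-methyl-3,5-dioxohexanoic acid (C4 racemic and labile) | CC(=O)C(C)C(=O)CC(=O)O | intermediate
3 | 4-hydroxy-5,6-dimethyl-2H-pyran-2-one | CC1=C(C)C(O)=CC(=O)O1 | intermediate
4 | butanoic acid | CCCC(=O)O | starting material
5 | 5,6-dimethyl-2-oxo-2H-pyran-4-yl butanoate | CCCC(=O)OC1=CC(=O)OC(C)=C1C | intermediate
6 | 3-butanoyl-4-hydroxy-5,6-dimethyl-2H-pyran-2-one | CCCC(=O)C1=C(O)C(C)=C(C)OC1=O | intermediate
7 | 3-butanoyl-4-methoxy-5,6-dimethyl-2H-pyran-2-one | CCCC(=O)C1=C(OC)C(C)=C(C)OC1=O | intermediate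
8 | 3-butanoyl-6-[(E)-2-(dimethylamino)ethenyl]-4-methoxy-5-methyl-2H-pyran-2-one | CCCC(=O)C1=C(OC)C(C)=C(/C=C/N(C)C)OC1=O | intermediate
9 | 1-(2,4,6-trihydroxyphenyl)propan-1-one (flopropione) | CCC(=O)c1c(O)cc(O)cc1O | starting material
10 | 3,5-dihydroxy-6,6-dimethyl-2-propanoylcyclohexa-2,4-dien-1-one (propionylfilicinic acid) | CCC(=O)C1=C(O)C=C(O)C(C)(C)C1=O | intermediate
11 | 3-butanoyl-6-[2-(2-hydroxy-5,5-dimethyl-4,6-dioxo-3-propanoylcyclohex-2-en-1-ylidene)ethyl]-4-methoxy-5-methyl-2H-pyran-2-one (exocyclic C=C geometry undefined, both forms converge) | CCC(=O)C1=C(O)C(=CCC2=C(C)C(OC)=C(C(=O)CCC)C(=O)O2)C(=O)C(C)(C)C1=O | intermediate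
12 | 3-butanoyl-6-[2-(2,6-dihydroxy-3,3-dimethyl-4-oxo-5-propanoylcyclohexa-1,5-dien-1-yl)ethyl]-4-methoxy-5-methyl-2H-pyran-2-one | O=C1OC(CCC2=C(O)C(C)(C)C(=O)C(C(=O)CC)=C2O)=C(C)C(OC)=C1C(=O)CCC | intermediate
13 | methyl (E)-2-butanoyl-7-(2,6-dihydroxy-3,3-dimethyl-4-oxo-5-propanoylcyclohexa-1,5-dien-1-yl)-3-methoxy-4-methyl-5-oxohept-2-enoate (C4 racemic and labile) | COC(=O)/C(C(=O)CCC)=C(/OC)C(C)C(=O)CCC1=C(O)C(C)(C)C(=O)C(C(=O)CC)=C1O | intermediate
14 | aspidin PB, 1-{3-[(2,6-dihydroxy-3,3-dimethyl-4-oxo-5-propanoylcyclohexa-1,5-dien-1-yl)methyl]-2,4-dihydroxy-6-methoxy-5-methylphenyl}butan-1-one (achiral) | CCCC(=O)c1c(O)c(CC2=C(O)C(C)(C)C(=O)C(C(=O)CC)=C2O)c(O)c(C)c1OC | target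

Total step count: 8. Longest linear sequence: 7 (steps 1, 2, 3, 4, 5, 7, 8).

Steps most likely to fail

1. Step 8. The ring-opened material may rest as its doubly stabilised vinylogous anion. Enolisation toward the chain CH2 and ring closure would then be too slow at temperatures the product tolerates. On forcing, E/Z scrambling of the push–pull alkene opens the aldol-type closures through the butyryl group, methoxide may strip the butyryl group by retro-Claisen cleavage, and the finished methylene bridge may redistribute in hot base.
Fallback (sets out from 10, comes back at 14): ring A is made as a free monomer by arene chemistry and joined to ring B by the classical formaldehyde bridging of acylphloroglucinols. Purchased 2-methylphloroglucinol (Cc1c(O)cc(O)cc1O) is acylated with butyryl chloride and AlCl3 (Friedel–Crafts; the two free positions are equivalent) to 1-(2,4,6-trihydroxy-3-methylphenyl)butan-1-one F1. MOMCl (2 equiv) and i-Pr2NEt cap the hydroxyl para to the ketone and the less hindered ortho hydroxyl, which leaves the chelated hydroxyl between butyryl and methyl free in 1-[2-hydroxy-4,6-bis(methoxymethoxy)-3-methylphenyl]butan-1-one F2. Me2SO4/K2CO3 in hot acetone gives 1-[2-methoxy-4,6-bis(methoxymethoxy)-3-methylphenyl]butan-1-one F3. HCl in MeOH then frees 1-(4,6-dihydroxy-2-methoxy-3-methylphenyl)butan-1-one F4 (pseudo-aspidinol). F4 and 10 are condensed with aqueous formaldehyde in dilute KOH at 0 °C to rt (Knoevenagel condensation, then Michael addition of the second enolate). Compound 14 is separated by chromatography from the two symmetrical dimers that a statistical coupling also gives.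

2. Step 5. Condensation at the butyryl α-methylene may compete with reaction at the 6-methyl group, and amine-derived species may exchange the activated 4-methoxy group on prolonged heating.
Fallback (sets out from 3, comes back at 12): the two-carbon arm is installed before any butyryl group exists. Pyrone 3 is converted into its O,C-dianion (LDA, 2.2 equiv, THF, −78 °C) and alkylated at the 6-methyl carbon with benzyl chloromethyl ether to 6-[2-(benzyloxy)ethyl]-4-hydroxy-5-methyl-2H-pyran-2-one F5. Butanoic acid/DCC/DMAP as in step 3 gives 6-[2-(benzyloxy)ethyl]-3-butanoyl-4-hydroxy-5-methyl-2H-pyran-2-one F6. Me2SO4/K2CO3 as in step 4 gives 6-[2-(benzyloxy)ethyl]-3-butanoyl-4-methoxy-5-methyl-2H-pyran-2-one F7. Hydrogenolysis (H2, Pd/C, EtOAc) gives 3-butanoyl-6-(2-hydroxyethyl)-4-methoxy-5-methyl-2H-pyran-2-one F8. Dess–Martin oxidation gives (5-butanoyl-4-methoxy-3-methyl-6-oxo-6H-pyran-2-yl)acetaldehyde F9, which is used at once. Organocatalytic three-component reductive alkylation of 10 with F9 and Hantzsch ester (L-proline cat., CH2Cl2, rt) gives 12.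

3. Step 7. Hydride transfer to the protonated enamine may run ahead of C–C bond formation, C-protonation of the strongly delocalised enamine may be sluggish at a temperature the dihydropyridine tolerates, or a second molecule of 10 may add to the alkylidene before it is reduced.
Fallback (sets out from 8 and 10, comes back at 12): bond formation and reduction are separated, and the hydride donor is replaced by heterogeneous hydrogenation. Compounds 8 and 10 (1:1) are heated in AcOH without reductant, which is the acid-mediated displacement of the dimethylamino group by a cyclic 1,3-dicarbonyl C-nucleophile. The product is isolated as its conjugated tautomer, 3-butanoyl-6-[(E)-2-(2,6-dihydroxy-3,3-dimethyl-4-oxo-5-propanoylcyclohexa-1,5-dien-1-yl)ethenyl]-4-methoxy-5-methyl-2H-pyran-2-one F10. Its only disubstituted alkene is then saturated with H2 over Pd/C in EtOAc to give 12, the fully substituted pyrone and ring B double bonds being left untouched.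

Further compounds
F1 | step 8 | 1-(2,4,6-trihydroxy-3-methylphenyl)butan-1-one | CCCC(=O)c1c(O)cc(O)c(C)c1O
F2 | step 8 | 1-[2-hydroxy-4,6-bis(methoxymethoxy)-3-methylphenyl]butan-1-one | CCCC(=O)c1c(OCOC)cc(OCOC)c(C)c1O
F3 | step 8 | 1-[2-methoxy-4,6-bis(methoxymethoxy)-3-methylphenyl]butan-1-one | CCCC(=O)c1c(OCOC)cc(OCOC)c(C)c1OC
F4 | step 8 | 1-(4,6-dihydroxy-2-methoxy-3-methylphenyl)butan-1-one | CCCC(=O)c1c(O)cc(O)c(C)c1OC
F5 | step 5 | 6-[2-(benzyloxy)ethyl]-4-hydroxy-5-methyl-2H-pyran-2-one | CC1=C(CCOCc2ccccc2)OC(=O)C=C1O
F6 | step 5 | 6-[2-(benzyloxy)ethyl]-3-butanoyl-4-hydroxy-5-methyl-2H-pyran-2-one | CCCC(=O)C1=C(O)C(C)=C(CCOCc2ccccc2)OC1=O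
F7 | step 5 | 6-[2-(benzyloxy)ethyl]-3-butanoyl-4-methoxy-5-methyl-2H-pyran-2-one | CCCC(=O)C1=C(OC)C(C)=C(CCOCc2ccccc2)OC1=O
F8 | step 5 | 3-butanoyl-6-(2-hydroxyethyl)-4-methoxy-5-methyl-2H-pyran-2-one | CCCC(=O)C1=C(OC)C(C)=C(CCO)OC1=O
F9 | step 5 | (5-butanoyl-4-methoxy-3-methyl-6-oxo-6H-pyran-2-yl)acetaldehyde | CCCC(=O)C1=C(OC)C(C)=C(CC=O)OC1=O
F10 | step 7 | 3-butanoyl-6-[(E)-2-(2,6-dihydroxy-3,3-dimethyl-4-oxo-5-propanoylcyclohexa-1,5-dien-1-yl)ethenyl]-4-methoxy-5-methyl-2H-pyran-2-one | CCC(=O)C1=C(O)C(/C=C/C2=C(C)C(OC)=C(C(=O)CCC)C(=O)O2)=C(O)C(C)(C)C1=O
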